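3 questions stand on this flask, and I read two things for them: how fast the substrate goes while the gas phase is held, and where the target stands in the latest readings.

| flask | substrate | gas phase | remark | time |
|---|---|---|---|---|
| east | 0.70 M | 97 mM (held) | run made earlier |  |
| west | 1.1 M | 97 mM (held) | run made earlier |  |
| flask | 0.50 M | 97 mM (held) |  | 20 h |

| run | time / h | target / % | substrate / % |
|---|---|---|---|
| east | 2.00 | 32.3 | 46.1 |
| east | 3.00 | 33.0 | 30.7 |
| east | 5.00 | 27.2 | 13.8 |
| east | 8.00 | 15.8 | 0.2 |
| east | 15.0 | 10.3 | 2.1 |
| east | 25.0 | 10.0 | 0.6 |
| west | 4.00 | 30.2 | 25.2 |
| west | 8.00 | 18.4 | 4.2 |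
| west | 12.0 | 12.3 | 0.7 |
| west | 15.0 | 10.6 | 0 |
| west | 20.0 | 9.8 | 0 |
| west | 25.0 | 10.1 | 0 |

(each reading ± 1 percentage point)

- at the start none of the gas phase is in solution

- the target standing at 20 h, as a percentage of the substrate charged
- the change that raises the amount of target at 20 h, in percent of the substrate charged most ("none" if none brings more than 2 percentage points) (teal / violet / none)
- amount of target at 20 h, in percent of the substrate charged, after teal

- teal: doubling the transfer coefficient of the gas phase, all else as stated
- violet: doubling the saturation concentration of gas phase, all else as stated

My balance on the substrate is that c(substrate) falls in proportion to itself. The east run at 5.00 h gives 0.396 /h, my clearing constant k, the fractional fall of c(substrate) per hour read as pseudo-first-order.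

First, the charge. By hand, if gas uptake set the pace, the fall in M per hour would stay put and the percent fall would slow at the larger charge. But the west run at 8.00 h gives 0.396 /h, a reading with wide scatter, so I carry k to 0.50 M.

Next, the time. The lifetime 2.52 h is short against 20 h, so k leaves 0.0363% of the substrate in this flask. The latest target readings stand near 9.97%, and that is my answer.

Last, teal and violet. By hand, either could shorten the lifetime, but a faster flask reaches that late level sooner. No run varied the gas, so I answer none, and the same level after teal, as a judgement.

The forecast gives 10% (9.2% to 11%), none, and 10% after teal, holding that “That plateau does not depend on loading”.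

The flask gives 11.1%, none, and 11.1% after teal, which is 1.1 percentage points above my late level; teal moves it −0.0091 points and violet −0.015 points. The answer shifts by 5 points once the time is cut to 8.10 h, where k leaves 4.05% of the substrate.

    gas phase ⇌ dissolved gas, rate k1*(csat - [dissolved gas]) (kL = 0.00164 /s)
    substrate + dissolved gas → target (k = 0.00208 /M/s)
    2 dissolved gas → homo dimer (k = 0.00272 /M/s)
    dissolved gas → decomposed reagent (k = 1.36 × 10⁻⁴ /s)
    target ⇌ isomer of the product (K = 8.00, k = 1.46 × 10⁻⁴ /s)

In the neighbour flask, left until 5.0 h, k gives 13.8% of the substrate left. The computed flask holds 10%, with target at 26.5%, above the late level.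

(Readings and results stem from a simulated flask with constants of no real substance; scatter was added.)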